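**Retrosynthetic overview**

1. Target ⇒ benzyl ester of the 8‑hydroxy acid; the tertiary 8‑OH is acetylated late and the benzyl ester is removed by hydrogenolysis.
2. Key disconnection C12–C13: C12 of a bicyclic C16 lactol acts as a carbanion equivalent (N–H hydrazone, ruthenium catalysis, loss of N2) and adds to C3 of benzyl (E)‑crotonate; this step also sets C13.
3. Lactol ⇒ 8‑hydroxy ester ⇒ 8(17)‑methylene ester (Markovnikov hydration sets C8) ⇒ 8‑ketone; C9–C11 comes from alkylation of the enolate released by cis‑selective methyl cuprate addition (C10) to a bicyclic enone.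
4. Enone (C5 set by enantioselective β,γ→α,β isomerisation) ⇒ Birch reduction of 6‑methoxy‑1,1‑dimethyltetralin ⇒ 6‑methoxy‑1‑tetralone.
5. Ring order: no carbocycle is built. Ring A is the saturated ring of the tetralone and ring B is its anisole ring after dearomatisation; a lactol ring is closed in step 7 and opened again in the key step.

Assumption: the SMILES is read literally, as the A/B‑cis (5β‑H) compound (5R,8R,9R,10S,13S)‑8‑acetoxylabdan‑15‑oic acid, the 5‑epimer of labdanolic acid acetate, so trans‑fused feedstocks such as sclareolide cannot supply the core. Labdane numbering is used in the comments: naphthalene C‑1 = C‑9, C‑2 = C‑8, C‑4a = C‑5, C‑8a = C‑10, pentanoate C‑3 = C‑13.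

**Route**

Step 1
Reactants: 1 methoxytetralone (6‑methoxy‑3,4‑dihydronaphthalen‑1(2H)‑one)
Product: 2 gem‑dimethyl tetralin (6‑methoxy‑1,1‑dimethyl‑1,2,3,4‑tetrahydronaphthalene)
Conditions: Me2Zn, TiCl4 (forms Me2TiCl2), CH2Cl2, −40 °C → rt
Reagents that add atoms: dimethylzinc Me2Zn, C[Zn]C
Why: Reetz geminal dimethylation: Me2TiCl2 adds to the aryl ketone and the titanium alkoxide ionises to the para‑methoxy‑stabilised benzylic cation, which takes the second methyl; no stereocentre is formed.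

Step 2
Reactants: 2 gem‑dimethyl tetralin
Product: 4 β,γ‑enone (5,5‑dimethyl‑3,4,5,6,7,8‑hexahydronaphthalen‑2(1H)‑one), via enol ether 3 (not isolated)
Conditions: Li, NH3(l), t‑BuOH, THF, −78 → −33 °C; then (CO2H)2, MeOH/H2O, rt
Reagents that add atoms: water, O
Why: Birch reduction gives the 2,5‑dihydroanisole with the tetrasubstituted ring‑fusion alkene intact, and mild oxalic acid hydrolysis of the enol ether gives the unconjugated β,γ‑enone without moving the double bond; no stereocentre is formed.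

Step 3
Reactants: 4 β,γ‑enone
Product: 5 (4aR)‑enone ((4aR)‑5,5‑dimethyl‑4,4a,5,6,7,8‑hexahydronaphthalen‑2(3H)‑one)
Conditions: 9‑amino‑9‑deoxy‑epi‑quinine (10 mol%), CF3CO2H (20 mol%), toluene, −20 °C
Reagents that add atoms: none
Why: Known cinchona primary‑amine catalysed enantioselective β,γ→α,β isomerisation of Birch‑derived cyclohexenones: the dienamine is protonated at the γ‑carbon (C‑4a, future C‑5) on one face by the catalyst's ammonium group, which sets the (4aR) centre; the quinidine‑derived pseudo‑enantiomer is used if the sense of induction is the reverse.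

Step 4
Reactants: 5 (4aR)‑enone; 6 ethyl bromoacetate
Product: 8 keto ester (ethyl 2‑[(1R,4aR,8aS)‑5,5,8a‑trimethyl‑2‑oxodecahydronaphthalen‑1‑yl]acetate), via lithium enolate 7 (not isolated)
Conditions: Me2CuLi, Et2O, −20 °C; then 6, HMPA, THF, −20 °C → rt
Reagents that add atoms: lithium dimethylcuprate Me2CuLi, [Li+].C[Cu-]C
Why: Conjugate addition with enolate trapping: the cuprate attacks C‑8a axially, anti to the pseudo‑axial C4a–C5 bond (enforced by allylic strain from the gem‑dimethyl group), giving the cis ring fusion (angular CH3 cis to 4a‑H) as in classical octalone methylations, and the regiodefined enolate 7 is alkylated by 6 on its convex face, anti to the pseudo‑axial ring A bond at C‑8a, so the acetate arm (C‑9 side chain) ends cis to the angular methyl.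

Step 5
Reactants: 8 keto ester
Product: 9 methylene ester (ethyl 2‑[(1S,4aR,8aS)‑5,5,8a‑trimethyl‑2‑methylidenedecahydronaphthalen‑1‑yl]acetate)
Conditions: Zn, CH2Br2, TiCl4, THF/CH2Cl2, 0 °C → rt
Reagents that add atoms: dibromomethane, BrCBr
Why: Takai–Lombardo methylenation: the non‑basic gem‑dimetallic reagent methylenates the hindered ketone chemoselectively beside the ester and does not epimerise the α‑stereocentre (its label changes from R to S only because the priorities change).

Step 6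
Reactants: 9 methylene ester
Product: 10 hydroxy ester (ethyl 2‑[(1R,2R,4aR,8aS)‑2‑hydroxy‑2,5,5,8a‑tetramethyldecahydronaphthalen‑1‑yl]acetate)
Conditions: Co(acac)2 (20 mol%), PhSiH3, O2 (1 atm), i‑PrOH/THF, rt
Reagents that add atoms: dioxygen, O=O
Why: Mukaiyama (Markovnikov) hydration by hydrogen‑atom transfer: H• adds to the CH2 terminus and the tertiary C‑2 radical is oxygenated on the α‑face, away from the cis side chain at C‑1 and the 1,3‑related angular methyl (the face preference that labd‑8(17)‑enes show), giving the 2α‑OH/2β‑CH3 carbinol (C‑8).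

Step 7
Reactants: 10 hydroxy ester
Product: 11 lactol ((3aR,5aR,9aS,9bR)‑3a,6,6,9a‑tetramethyldodecahydronaphtho[2,1‑b]furan‑2‑ol, both C‑2 epimers)
Conditions: i‑Bu2AlH (2.5 equiv), CH2Cl2, −78 °C; aq. potassium sodium tartrate
Reagents that add atoms: none
Why: i‑Bu2AlH half‑reduction of the ester to the aldehyde oxidation level, held as the aluminium hemiacetal by the neighbouring tertiary alkoxide, gives the lactol on work‑up (the same behaviour as sclareolide going to its lactol); any lactone formed from 10 converges to the same product and no ring stereocentre is touched.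

Step 8
Reactants: 11 lactol; 12 benzyl (2E)‑but‑2‑enoate
Product: 14 benzyl hydroxy ester (benzyl (3S)‑5‑[(1R,2R,4aR,8aS)‑2‑hydroxy‑2,5,5,8a‑tetramethyldecahydronaphthalen‑1‑yl]‑3‑methylpentanoate), via hydrazone 13 (not isolated)
Conditions: N2H4·H2O, THF, rt; then 12, [Ru(p‑cymene)Cl2]2 (2.5 mol%), Me‑BPE (6 mol%, enantiomer chosen for the 13S configuration), K3PO4, CsF, THF, 50 °C
Reagents that add atoms: hydrazine (as monohydrate), NN
Why: Proposed new method: the N–H hydrazone of the open aldehyde form of 11 is an alkyl‑carbanion equivalent under [Ru(p‑cymene)Cl2]2/bisphosphine/base (closest known reaction: the racemic, dmpe‑based ruthenium‑catalysed umpolung conjugate addition of aldehyde hydrazones to α,β‑unsaturated esters), so the normally electrophilic C‑12 attacks the normally electrophilic C‑3 of the crotonate inside the ruthenium coordination sphere through a six‑membered Ru–N–N=C/C=C array and N2 is then lost to leave C‑12 as CH2; replacing dmpe by its C2‑symmetric chiral analogue 1,2‑bis(trans‑2,5‑dimethylphospholan‑1‑yl)ethane is proposed to make the ruthenium‑bound crotonate face‑selective and set C‑13 as S (one calibration run settles the choice of ligand enantiomer, since the remote ring stereocentres exert no bias).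

Step 9
Reactants: 14 benzyl hydroxy ester
Product: 15 benzyl acetoxy ester (benzyl (3S)‑5‑[(1R,2R,4aR,8aS)‑2‑(acetyloxy)‑2,5,5,8a‑tetramethyldecahydronaphthalen‑1‑yl]‑3‑methylpentanoate)
Conditions: AcCl, PhNMe2, CH2Cl2, 0 → 40 °C
Reagents that add atoms: acetyl chloride, CC(=O)Cl
Why: O‑Acylation of the hindered tertiary alcohol with AcCl/N,N‑dimethylaniline (the standard method for the 8‑hydroxyl of sclareol‑type carbinols), with retention because the C–O bond is not broken.

Step 10
Reactants: 15 benzyl acetoxy ester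
Product: 16 target ((3S)‑5‑[(1R,2R,4aR,8aS)‑2‑(acetyloxy)‑2,5,5,8a‑tetramethyldecahydronaphthalen‑1‑yl]‑3‑methylpentanoic acid)
Conditions: H2 (1 atm), Pd/C, EtOAc, rt
Reagents that add atoms: none
Why: Hydrogenolysis of the benzyl ester over Pd/C; the tertiary acetate and all five stereocentres are untouched.

**Compound list**

1 | 6‑methoxy‑3,4‑dihydronaphthalen‑1(2H)‑one (6‑methoxy‑1‑tetralone) | COc1ccc2c(c1)CCCC2=O | starting material
2 | 6‑methoxy‑1,1‑dimethyl‑1,2,3,4‑tetrahydronaphthalene | COc1ccc2c(c1)CCCC2(C)C | intermediate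
3 | 6‑methoxy‑1,1‑dimethyl‑1,2,3,4,5,8‑hexahydronaphthalene (Birch enol ether) | COC1=CCC2=C(C1)CCCC2(C)C | intermediate
4 | 5,5‑dimethyl‑3,4,5,6,7,8‑hexahydronaphthalen‑2(1H)‑one | O=C1CCC2=C(C1)CCCC2(C)C | intermediate
5 | (4aR)‑5,5‑dimethyl‑4,4a,5,6,7,8‑hexahydronaphthalen‑2(3H)‑one | O=C1CC[C@@H]2C(C)(C)CCCC2=C1 | intermediate
6 | ethyl bromoacetate | CCOC(=O)CBr | starting material
7 | lithium (4aR,8aS)‑5,5,8a‑trimethyl‑3,4,4a,5,6,7,8,8a‑octahydronaphthalen‑2‑olate (cis‑fused enolate) | [Li]OC1=C[C@@]2(C)CCCC(C)(C)[C@H]2CC1 | intermediate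
8 | ethyl 2‑[(1R,4aR,8aS)‑5,5,8a‑trimethyl‑2‑oxodecahydronaphthalen‑1‑yl]acetate (cis‑fused; side chain cis to angular CH3) | O=C1CC[C@@H]2C(C)(C)CCC[C@]2(C)[C@H]1CC(=O)OCC | intermediate
9 | ethyl 2‑[(1S,4aR,8aS)‑5,5,8a‑trimethyl‑2‑methylidenedecahydronaphthalen‑1‑yl]acetate | C=C1CC[C@@H]2C(C)(C)CCC[C@]2(C)[C@H]1CC(=O)OCC | intermediate
10 | ethyl 2‑[(1R,2R,4aR,8aS)‑2‑hydroxy‑2,5,5,8a‑tetramethyldecahydronaphthalen‑1‑yl]acetate | O[C@]1(C)CC[C@@H]2C(C)(C)CCC[C@]2(C)[C@H]1CC(=O)OCC | intermediate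
11 | (3aR,5aR,9aS,9bR)‑3a,6,6,9a‑tetramethyldodecahydronaphtho[2,1‑b]furan‑2‑ol (lactol, C‑2 epimers) | OC1C[C@H]2[C@](C)(O1)CC[C@@H]3C(C)(C)CCC[C@]23C | intermediate
12 | benzyl (2E)‑but‑2‑enoate (benzyl crotonate) | C/C=C/C(=O)OCc1ccccc1 | starting material
13 | (1R,2R,4aR,8aS)‑1‑(2‑hydrazinylideneethyl)‑2,5,5,8a‑tetramethyldecahydronaphthalen‑2‑ol | NN=CC[C@H]1[C@](C)(O)CC[C@@H]2C(C)(C)CCC[C@]12C | intermediate
14 | benzyl (3S)‑5‑[(1R,2R,4aR,8aS)‑2‑hydroxy‑2,5,5,8a‑tetramethyldecahydronaphthalen‑1‑yl]‑3‑methylpentanoate | O[C@]1(C)CC[C@@H]2C(C)(C)CCC[C@]2(C)[C@H]1CC[C@H](C)CC(=O)OCc1ccccc1 | intermediate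
15 | benzyl (3S)‑5‑[(1R,2R,4aR,8aS)‑2‑(acetyloxy)‑2,5,5,8a‑tetramethyldecahydronaphthalen‑1‑yl]‑3‑methylpentanoate | CC(=O)O[C@]1(C)CC[C@@H]2C(C)(C)CCC[C@]2(C)[C@H]1CC[C@H](C)CC(=O)OCc1ccccc1 | intermediate
16 | (3S)‑5‑[(1R,2R,4aR,8aS)‑2‑(acetyloxy)‑2,5,5,8a‑tetramethyldecahydronaphthalen‑1‑yl]‑3‑methylpentanoic acid = (5R,8R,9R,10S,13S)‑8‑acetoxylabdan‑15‑oic acid | CC(=O)O[C@]1(C)CC[C@@H]2C(C)(C)CCC[C@]2(C)[C@H]1CC[C@H](C)CC(=O)O | target

**Count and risks**

Total steps: 10. Longest linear sequence: 10 steps (1 → 16).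

The three steps most likely to fail:

Step 8 (reactivity of the hindered lactol‑derived hydrazone and control of C‑13). The fallback sets out from lactol 11 and comes back at target 16. Lactol 11 is thioacetalised with propane‑1,3‑dithiol and BF3·OEt2 to the hydroxy dithiane F1. Its dianion (2.2 equiv n‑BuLi, THF/HMPA, −78 °C; a Corey–Seebach acyl‑anion equivalent) is added 1,4 to 8‑phenylmenthyl (E)‑crotonate F2, made from 8‑phenylmenthol (whichever enantiomer leads to the 3R adduct) and crotonyl chloride. The phenyl group shields one face of the s‑trans enoate, which leads to the adduct F3 with the required C‑13 configuration. Raney Ni desulfurisation turns the dithiane carbon into CH2 and gives the 8‑phenylmenthyl ester F4. Saponification (KOH, EtOH, reflux) gives the hydroxy acid F5 with recovery of the auxiliary. Acetylation as in step 9 (AcCl, PhNMe2; the mixed anhydride is hydrolysed on aqueous work‑up) gives 16.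

Step 3 (enantioselective γ‑protonation next to a quaternary carbon). The fallback sets out from 4 and comes back at 5. Enone 4 is conjugated with DBU to the racemic enone F6, and the antipodes are separated by preparative chromatography on a chiral stationary phase. The unwanted antipode is racemised through its dienolate (t‑BuOK) and recycled.

Step 6 (face selectivity of the radical hydration). The fallback sets out from 9 and comes back at 11. Alkene 9 is epoxidised with m‑CPBA, which delivers oxygen directly to the α‑face, to give the spiro‑epoxide F7. LiAlH4 opens the epoxide at its CH2 carbon and reduces the ester, giving the diol F8. Dess–Martin periodinane oxidises the primary alcohol, and the resulting hydroxy aldehyde closes to lactol 11.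

**Further compounds**

F1 | step 8 | (1R,2R,4aR,8aS)‑1‑(1,3‑dithian‑2‑ylmethyl)‑2,5,5,8a‑tetramethyldecahydronaphthalen‑2‑ol | O[C@]1(C)CC[C@@H]2C(C)(C)CCC[C@]2(C)[C@H]1CC1SCCCS1
F2 | step 8 | 5‑methyl‑2‑(2‑phenylpropan‑2‑yl)cyclohexyl (2E)‑but‑2‑enoate (8‑phenylmenthyl crotonate, one enantiomer; the SMILES of F2–F4 omit the stereocentres of the 8‑phenylmenthyl group) | CC(C)(c1ccccc1)C1CCC(C)CC1OC(=O)/C=C/C
F3 | step 8 | 5‑methyl‑2‑(2‑phenylpropan‑2‑yl)cyclohexyl (3R)‑3‑(2‑{[(1R,2R,4aR,8aS)‑2‑hydroxy‑2,5,5,8a‑tetramethyldecahydronaphthalen‑1‑yl]methyl}‑1,3‑dithian‑2‑yl)butanoate | O[C@]1(C)CC[C@@H]2C(C)(C)CCC[C@]2(C)[C@H]1CC1(SCCCS1)[C@H](C)CC(=O)OC1CC(C)CCC1C(C)(C)c1ccccc1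
F4 | step 8 | 5‑methyl‑2‑(2‑phenylpropan‑2‑yl)cyclohexyl (3S)‑5‑[(1R,2R,4aR,8aS)‑2‑hydroxy‑2,5,5,8a‑tetramethyldecahydronaphthalen‑1‑yl]‑3‑methylpentanoate | O[C@]1(C)CC[C@@H]2C(C)(C)CCC[C@]2(C)[C@H]1CC[C@H](C)CC(=O)OC1CC(C)CCC1C(C)(C)c1ccccc1
F5 | step 8 | (3S)‑5‑[(1R,2R,4aR,8aS)‑2‑hydroxy‑2,5,5,8a‑tetramethyldecahydronaphthalen‑1‑yl]‑3‑methylpentanoic acid | O[C@]1(C)CC[C@@H]2C(C)(C)CCC[C@]2(C)[C@H]1CC[C@H](C)CC(=O)O
F6 | step 3 | racemic 5,5‑dimethyl‑4,4a,5,6,7,8‑hexahydronaphthalen‑2(3H)‑one | O=C1CCC2C(C)(C)CCCC2=C1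
F7 | step 6 | ethyl 2‑[(1R,2R,4aR,8aS)‑5,5,8a‑trimethyloctahydro‑1H‑spiro[naphthalene‑2,2′‑oxiran]‑1‑yl]acetate (epoxide oxygen α, trans to the side chain) | C1O[C@@]12CC[C@@H]3C(C)(C)CCC[C@]3(C)[C@H]2CC(=O)OCC
F8 | step 6 | (1R,2R,4aR,8aS)‑1‑(2‑hydroxyethyl)‑2,5,5,8a‑tetramethyldecahydronaphthalen‑2‑ol | O[C@]1(C)CC[C@@H]2C(C)(C)CCC[C@]2(C)[C@H]1CCO
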